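**Retrosynthetic overview**
1. Magnone B ⇐ double C–B oxidation of an oxolane carrying a 3-CH2Bpin group and a 4-[aryl(Bpin)methylidene] group. The alkenyl boronate is a masked aryl ketone, and C4 is set when the enol ketonises.
2. Bis-boronate ⇐ Ni(0)-catalysed diborylative cyclisation of an O-tethered 1,6-enyne (key step). It forms C3–C4 and the only ring, and sets C3 trans to the C2 aryl.
3. Enyne ⇐ Ir-catalysed asymmetric allylic etherification (sets C2) of a trimethoxycinnamyl carbonate with an aryl propargylic alcohol.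
4. Building blocks: methyl 3,4,5-trimethoxycinnamate, 4-iodoveratrole and propargyl alcohol. Net change from enyne to target is "+H2O2", with no protecting groups.

Assumption: the (Sa,Sc,Sc) Feringa-type phosphoramidite is taken to give the (S)-branched ether; this sense is from memory and must be confirmed on the first run (use the ligand antipode if it is opposite).

Ring numbering used below: O1, C2 (trimethoxyphenyl), C3 (CH2OH), C4 (aroyl), C5 (CH2).

**Step 1**
Reactants: 1, methyl (E)-3-(3,4,5-trimethoxyphenyl)prop-2-enoate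
Product: 2, (E)-3-(3,4,5-trimethoxyphenyl)prop-2-en-1-ol
Conditions: DIBAL-H (2.5 equiv), CH2Cl2, −78 → 0 °C
Reagents that add atoms: none
Why: DIBAL 1,2-reduction of an enoate gives the allylic alcohol without touching the alkene.

**Step 2**
Reactants: 2, (E)-3-(3,4,5-trimethoxyphenyl)prop-2-en-1-ol
Product: 3, tert-butyl (E)-3-(3,4,5-trimethoxyphenyl)prop-2-en-1-yl carbonate
Conditions: n-BuLi, THF, −78 °C; Boc2O, → rt
Reagents that add atoms: di-tert-butyl dicarbonate, CC(C)(C)OC(=O)OC(=O)OC(C)(C)C
Why: O-acylation of the lithium alkoxide; the tert-butyl carbonate is chosen so the leaving group (t-BuO−/CO2) does not compete as a nucleophile in step 4.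

**Step 3**
Reactants: 4, 4-iodo-1,2-dimethoxybenzene; 5, prop-2-yn-1-ol
Product: 6, 3-(3,4-dimethoxyphenyl)prop-2-yn-1-ol
Conditions: PdCl2(PPh3)2 (2 mol %), CuI (4 mol %), Et3N, rt
Reagents that add atoms: none
Why: Sonogashira coupling of an aryl iodide with a terminal alkyne; the free OH is tolerated.

**Step 4**
Reactants: 3, tert-butyl (E)-3-(3,4,5-trimethoxyphenyl)prop-2-en-1-yl carbonate; 6, 3-(3,4-dimethoxyphenyl)prop-2-yn-1-ol (1.5 equiv)
Product: 7, (S)-5-(1-{[3-(3,4-dimethoxyphenyl)prop-2-yn-1-yl]oxy}prop-2-en-1-yl)-1,2,3-trimethoxybenzene (branched allylic propargylic ether, S at the benzylic carbon = future C2)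
Conditions: 6, n-BuLi then CuI, THF, 0 °C; add 3, [Ir(cod)Cl]2 (2 mol %), (Sa,Sc,Sc)-binaphthol-derived bis(1-phenylethyl)phosphoramidite (4 mol %), THF, rt
Reagents that add atoms: none
Why: Ir-catalysed asymmetric allylic etherification; the copper alkoxide attacks the aryl-substituted terminus of the Ir π-allyl to give the branched ether, and the chiral cyclometallated Ir–phosphoramidite selects the allyl face, setting C2 as (S).

**Step 5 (key step)**
Reactants: 7, the (S)-enyne
Product: 8, 2-{[(2S,3S,4Z)-4-[(3,4-dimethoxyphenyl)(4,4,5,5-tetramethyl-1,3,2-dioxaborolan-2-yl)methylidene]-2-(3,4,5-trimethoxyphenyl)oxolan-3-yl]methyl}-4,4,5,5-tetramethyl-1,3,2-dioxaborolane (2-aryl and 3-CH2Bpin trans)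
Conditions: Ni(cod)2 (10 mol %), PCy3 (20 mol %), B2pin2 (1.2 equiv), toluene, 40 °C
Reagents that add atoms: bis(pinacolato)diboron, CC1(C)OB(OC1(C)C)B1OC(C)(C)C(C)(C)O1
Why: Ni(0)-catalysed diborylative 1,6-enyne cyclisation, a reported reaction class applied here to an untested substrate type. Oxidative cyclometallation gives a nickelacyclopentene (5-exo C3–C4 bond), then B–B metathesis and C–B reductive elimination; the C2 aryl takes the exo position of the forming bicyclic nickelacycle, so CH2[Ni] (→ CH2Bpin) ends up trans to it, which sets C3.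

**Step 6**
Reactants: 8, the bis-boronate
Product: 9, Magnone B, (3,4-dimethoxyphenyl)[(3R,4R,5S)-4-(hydroxymethyl)-5-(3,4,5-trimethoxyphenyl)oxolan-3-yl]methanone
Conditions: NaBO3·4H2O (8 equiv), THF/H2O 1:1, 0 °C → rt, 1–2 h; pH 7 buffer quench
Reagents that add atoms: sodium perborate, [Na+].[Na+].O[B-]1(O)OO[B-](O)(O)OO1
Why: Boronate oxidation converts alkyl–Bpin to CH2OH with retention and alkenyl–Bpin to the enol; ketonisation is a Zimmerman-type kinetic C-protonation of the exocyclic enol(ate) from the face anti to the adjacent C3 substituent, which places the aroyl group cis to CH2OH (C4 = R), and the short, cold, near-neutral conditions limit epimerisation.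

**Compound list**
1 | methyl (E)-3-(3,4,5-trimethoxyphenyl)prop-2-enoate | COC(=O)/C=C/c1cc(OC)c(OC)c(OC)c1 | starting material
2 | (E)-3-(3,4,5-trimethoxyphenyl)prop-2-en-1-ol | OC/C=C/c1cc(OC)c(OC)c(OC)c1 | intermediate
3 | tert-butyl (E)-3-(3,4,5-trimethoxyphenyl)prop-2-en-1-yl carbonate | CC(C)(C)OC(=O)OC/C=C/c1cc(OC)c(OC)c(OC)c1 | intermediate
4 | 4-iodo-1,2-dimethoxybenzene | COc1ccc(I)cc1OC | starting material
5 | prop-2-yn-1-ol | C#CCO | starting material
6 | 3-(3,4-dimethoxyphenyl)prop-2-yn-1-ol | OCC#Cc1ccc(OC)c(OC)c1 | intermediate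
7 | (S)-5-(1-{[3-(3,4-dimethoxyphenyl)prop-2-yn-1-yl]oxy}prop-2-en-1-yl)-1,2,3-trimethoxybenzene | C=C[C@H](OCC#Cc1ccc(OC)c(OC)c1)c1cc(OC)c(OC)c(OC)c1 | intermediate
8 | (2S,3S,4Z)-3-(Bpin-methyl)-4-[(3,4-dimethoxyphenyl)(Bpin)methylidene]-2-(3,4,5-trimethoxyphenyl)oxolane | COc1ccc(/C(B3OC(C)(C)C(C)(C)O3)=C2\CO[C@H](c3cc(OC)c(OC)c(OC)c3)[C@H]2CB2OC(C)(C)C(C)(C)O2)cc1OC | intermediate
9 | Magnone B, (3,4-dimethoxyphenyl)[(3R,4R,5S)-4-(hydroxymethyl)-5-(3,4,5-trimethoxyphenyl)oxolan-3-yl]methanone | COc1ccc(C(=O)[C@H]2CO[C@H](c3cc(OC)c(OC)c(OC)c3)[C@H]2CO)cc1OC | target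

**Totals**
Total steps: 6. Longest linear sequence: 5 (steps 1, 2, 4, 5, 6).

**Steps most likely to fail, with fallbacks**
1. Step 5. Risks are Ni(0) insertion into the allylic/benzylic C–O bond, simple alkyne diboration, and modest trans selectivity at C3. Fallback: switch to a radical ring closure. Epoxidise the vinyl group of 7 (either epoxide diastereomer serves) and run a Cp2TiCl epoxide-opening/5-exo-dig radical cyclisation to the 3-hydroxymethyl-4-benzylidene oxolane. Then silylate, hydroborate and oxidise the benzylidene from the face anti to C3, oxidise the benzylic alcohol (DDQ or MnO2), and desilylate.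
2. Step 6. C4 rests on kinetic protonation, so a cis/trans mixture or base epimerisation is possible. Fallback: fix C4 by ring fusion. Run steps 4–5 with propargyl alcohol itself (terminal alkyne); oxidation of that diboronate gives a hydroxy-aldehyde that funnels, through enol epimerisation, into the cis-fused lactol. Oxidise to the furofuranone lactone (TPAP/NMO), then add 3,4-dimethoxyphenyllithium at −78 °C; lactone opening gives Magnone B with C3/C4 cis by construction.
3. Step 4. Risks are ee and branched:linear ratio with an electron-rich cinnamyl carbonate and a propargylic alkoxide, plus the ligand-sense assumption. Fallback: make racemic 1-(3,4,5-trimethoxyphenyl)prop-2-en-1-ol from 3,4,5-trimethoxybenzaldehyde and vinylmagnesium bromide, resolve with CAL-B/vinyl acetate (the unreacted alcohol is S), and form 7 by Williamson alkylation with 3-(3,4-dimethoxyphenyl)prop-2-ynyl bromide (NaH, THF/DMF).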